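Each half of the dimer is traced back to a 3-dienylisoquinoline whose ring B (C4a, C5, C6, C7, C8, C8a) holds C6 as a ketal. In that ring C7 is a tertiary carbinol next to the C8 ketone on pyridine carbon C8a, an acyloin; the C7–C8 bond is therefore made by a carbene-catalysed crossed benzoin cyclisation, which closes ring B and sets C7 in one operation. Its precursor is a pyridine-3-carbaldehyde with the (S)-dienyl chain para to the formyl group and, ortho to it, a CH2 arm ending in a dioxolane-masked carbonyl and a methyl ketone. Acetylation, double N-alkylation with a four-carbon bis(triflate), ketal unmasking and C5 chlorination complete the target.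

Key step: step 10

Remarks on the chemistry:
- Locants: isoquinoline numbering (N2, C1, C3, C4, C4a, C5–C8, C8a) is used for bicyclic compounds and pyridine numbering for monocyclic ones.
- Assumption: the (5aR,10bS) antipode of the triazolium salt is taken to deliver 7S by analogy with 2-hydroxy-2-methyltetralone cyclisations; both antipodes are commercial, and the antipode is exchanged should the first batch prove to be 7R.
- C6 is brought in already masked (dithiane, then dioxolane). A free, enolisable C6 ketone beside the masked C8 aldehyde could close onto C8 under acid to give a pyrano[4,3-c]pyridine.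
- The dienyl chain is attached after all strong-base steps, because its allylic C–H at the stereocentre is vinylogously acidified by the pyridine.
- The C7 descriptor is S in 17, 18, 21 and 23 but R in 22 and F4; the arrangement in space is the same, and only the CIP ranking of C6 against C8 changes.

Step 1
Reactants: 1 (S)-2-methylbutan-1-ol; 2 2-(triphenylphosphoranylidene)propanal
Product: 4 (2E,4S)-2,4-dimethylhex-2-enal, via (S)-2-methylbutanal 3 (not isolated)
Conditions: TEMPO (1 mol %), KBr (10 mol %), NaOCl (1.1 equiv), NaHCO3, toluene–H2O, 0 °C; toluene layer dried, then 2 (0.9 equiv), 80 °C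
Reagents that add atoms: none
Why: Hypochlorite oxidation mediated by the nitroxyl radical (Anelli oxidation) should give the α-branched aldehyde without epimerisation, and the Wittig reaction with the formyl-stabilised ylide should then give the (E)-trisubstituted enal, the stereocentre coming unchanged from 1.

Step 2
Reactants: 4 (2E,4S)-2,4-dimethylhex-2-enal; 5 2-(dichloromethyl)-4,4,5,5-tetramethyl-1,3,2-dioxaborolane
Product: 6 2-[(1E,3E,5S)-3,5-dimethylhepta-1,3-dien-1-yl]-4,4,5,5-tetramethyl-1,3,2-dioxaborolane
Conditions: CrCl2 (8 equiv), LiI (4 equiv), THF, 25 °C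
Reagents that add atoms: none
Why: Takai–Utimoto boryl-olefination: the geminal dichromium reagent generated from 5 and divalent chromium adds to the aldehyde and eliminates to the (E)-alkenyl boronate under non-basic conditions that cannot touch the allylic stereocentre.

Step 3
Reactants: 7 6-chloro-4-methylpyridine-3-carbaldehyde
Product: 8 2-chloro-5-(1,3-dioxolan-2-yl)-4-methylpyridine
Conditions: HOCH2CH2OH (3 equiv), TsOH·H2O (5 mol %), toluene, reflux, Dean–Stark
Reagents that add atoms: ethylene glycol, OCCO
Why: Acid-catalysed acetalisation with azeotropic removal of water masks the formyl group against the carbanion chemistry of the next steps.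

Step 4
Reactants: 8 2-chloro-5-(1,3-dioxolan-2-yl)-4-methylpyridine
Product: 9 2-chloro-4-(chloromethyl)-5-(1,3-dioxolan-2-yl)pyridine
Conditions: LiN(iPr)2 (1.05 equiv), THF, −78 °C; cannulated into C2Cl6 (1.5 equiv), THF, −78 °C
Reagents that add atoms: hexachloroethane, ClC(Cl)(Cl)C(Cl)(Cl)Cl
Why: Lateral lithiation of the γ-methyl group, the most acidic C–H of a 2-chloro-4-picoline, followed by electrophilic chlorination of the picolyl anion with hexachloroethane (inverse addition, to avoid coupling with the product) should give the benzylic chloride.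

Step 5
Reactants: 9 2-chloro-4-(chloromethyl)-5-(1,3-dioxolan-2-yl)pyridine; 10 ethyl 1,3-dithiane-2-carboxylate
Product: 11 ethyl 2-{[2-chloro-5-(1,3-dioxolan-2-yl)pyridin-4-yl]methyl}-1,3-dithiane-2-carboxylate
Conditions: NaH (1.1 equiv), DMF, 0 °C; then 9, NaI (10 mol %), 0 → 25 °C
Reagents that add atoms: none
Why: SN2 alkylation of the sodium salt of the dithiane ester, a glyoxylate acyl-anion equivalent (Corey–Seebach-type umpolung), by the activated picolyl chloride forms the C5–C6 bond with C6 already at the masked ketone level.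

Step 6
Reactants: 11 ethyl 2-{[2-chloro-5-(1,3-dioxolan-2-yl)pyridin-4-yl]methyl}-1,3-dithiane-2-carboxylate
Product: 12 ethyl 2-{[2-chloro-5-(1,3-dioxolan-2-yl)pyridin-4-yl]methyl}-1,3-dioxolane-2-carboxylate
Conditions: PhI(OCOCF3)2 (1.5 equiv), HOCH2CH2OH (20 equiv), MeCN, 0 → 25 °C
Reagents that add atoms: ethylene glycol, OCCO
Why: Oxidative dethioketalisation with the hypervalent iodine reagent in the presence of ethylene glycol converts the dithiane directly into the dioxolane (S-activation, C–S ionisation, capture by the diol), so that a free C6 ketone never appears next to the masked aldehyde.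

Step 7
Reactants: 12 ethyl 2-{[2-chloro-5-(1,3-dioxolan-2-yl)pyridin-4-yl]methyl}-1,3-dioxolane-2-carboxylate
Product: 14 1-(2-{[2-chloro-5-(1,3-dioxolan-2-yl)pyridin-4-yl]methyl}-1,3-dioxolan-2-yl)ethan-1-one, via Weinreb amide 13 (not isolated)
Conditions: MeNH(OMe)·HCl (1.5 equiv), iPrMgCl (3.0 equiv), THF, −20 °C; then MeMgBr (3 equiv), −20 → 0 °C; aq. NH4Cl
Reagents that add atoms: methylmagnesium bromide, C[Mg]Br; N,O-dimethylhydroxylamine hydrochloride, Cl.CNOC (its atoms are held only in 13)
Why: Aminolysis of the ester by the chloromagnesium amide of N,O-dimethylhydroxylamine and Grignard addition to the resulting Weinreb amide, whose magnesium chelate resists a second addition, should give the methyl ketone in one flask without touching the chloropyridine or the dioxolanes.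

Step 8
Reactants: 14 1-(2-{[2-chloro-5-(1,3-dioxolan-2-yl)pyridin-4-yl]methyl}-1,3-dioxolan-2-yl)ethan-1-one
Product: 15 4-[(2-acetyl-1,3-dioxolan-2-yl)methyl]-6-chloropyridine-3-carbaldehyde
Conditions: 1 M HCl–THF (1:1), 40 °C
Reagents that add atoms: water, O
Why: Selective acetal hydrolysis: the aryl dioxolane on the barely basic chloropyridine ionises through a benzylic oxocarbenium ion, whereas the ketal next to the acetyl group would give a strongly destabilised cation and should stay intact.

Step 9
Reactants: 15 4-[(2-acetyl-1,3-dioxolan-2-yl)methyl]-6-chloropyridine-3-carbaldehyde; 6 2-[(1E,3E,5S)-3,5-dimethylhepta-1,3-dien-1-yl]-4,4,5,5-tetramethyl-1,3,2-dioxaborolane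
Product: 16 4-[(2-acetyl-1,3-dioxolan-2-yl)methyl]-6-[(1E,3E,5S)-3,5-dimethylhepta-1,3-dien-1-yl]pyridine-3-carbaldehyde
Conditions: PdCl2(dppf) (5 mol %), K3PO4 (2 equiv), 1,4-dioxane–H2O (10:1), 70 °C
Reagents that add atoms: none
Why: Suzuki–Miyaura coupling: the 2-chloropyridine, activated by the ring nitrogen and the para formyl group, adds oxidatively to zerovalent palladium and the alkenyl boronate transfers with retention of the (E,E) geometry, the chain being attached only now so that its allylic stereocentre never meets a strong base.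

Step 10
Reactants: 16 4-[(2-acetyl-1,3-dioxolan-2-yl)methyl]-6-[(1E,3E,5S)-3,5-dimethylhepta-1,3-dien-1-yl]pyridine-3-carbaldehyde
Product: 17 (7S)-3-[(1E,3E,5S)-3,5-dimethylhepta-1,3-dien-1-yl]-7-hydroxy-7-methyl-5,7-dihydroisoquinoline-6,8-dione 6-(ethylene ketal)
Conditions: (5aR,10bS)-2-(pentafluorophenyl)-5a,10b-dihydro-4H,6H-indeno[2,1-b][1,2,4]triazolo[4,3-d][1,4]oxazin-2-ium tetrafluoroborate (15 mol %), Et3N (15 mol %), THF (0.05 M), 25 °C, argon; AcOH quench at full conversion
Reagents that add atoms: none
Why: The carbene released from the triazolium salt adds to the formyl group, proton transfer gives the enaminol (acyl anion equivalent), this attacks the methyl ketone carbonyl, and collapse of the adduct releases the carbene and the α-hydroxy ketone, so that C7–C8 is formed. The closest known reaction is the triazolium-catalysed enantioselective aldehyde–ketone crossed benzoin cyclisation that gives 2-hydroxy-2-methyltetralones. Ring B closes in a 6-exo-trig mode. The configuration at C7 is decided by the catalyst, whose fused aminoindanol backbone shields one face of the enaminol so that the ketone offers a single enantioface, the remote side-chain centre having no influence. The step needs chemoselectivity (acyl anion onto the ketone instead of aldol closure or intermolecular benzoin) and enantioface selectivity: the non-enolisable heteroaryl aldehyde is the only possible acyl-anion donor, the dioxolane removes C6 as a competing acceptor while activating the ketone inductively and favouring ring closure by geminal disubstitution, and the weak amine base at high dilution keeps the methyl ketone from enolising and the aldehyde from dimerising.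

Step 11
Reactants: 17 (7S)-3-[(1E,3E,5S)-3,5-dimethylhepta-1,3-dien-1-yl]-7-hydroxy-7-methyl-5,7-dihydroisoquinoline-6,8-dione 6-(ethylene ketal)
Product: 18 (7S)-7-acetoxy-3-[(1E,3E,5S)-3,5-dimethylhepta-1,3-dien-1-yl]-7-methyl-5,7-dihydroisoquinoline-6,8-dione 6-(ethylene ketal)
Conditions: Ac2O (5 equiv), Et3N (6 equiv), DMAP (20 mol %), CH2Cl2, 25 °C
Reagents that add atoms: acetic anhydride, CC(=O)OC(C)=O
Why: DMAP-catalysed acylation (through the N-acetylpyridinium ion) esterifies the tertiary α-ketol without touching the quaternary stereocentre and removes the only other nucleophile before the alkylation.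

Step 12
Reactants: 19 butane-1,4-diol
Product: 20 butane-1,4-diyl bis(trifluoromethanesulfonate)
Conditions: Tf2O (2.4 equiv), pyridine (2.4 equiv), CH2Cl2, −78 → 0 °C, diol added to the anhydride; used at once
Reagents that add atoms: trifluoromethanesulfonic anhydride, O=S(=O)(OS(=O)(=O)C(F)(F)F)C(F)(F)F
Why: O-Sulfonylation of both primary hydroxyl groups, with the diol added to excess anhydride, outruns cyclisation of the mono-triflate, and any tetrahydrofuran formed is reopened by the anhydride to the same bis(triflate).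

Step 13
Reactants: 18 (7S)-7-acetoxy-3-[(1E,3E,5S)-3,5-dimethylhepta-1,3-dien-1-yl]-7-methyl-5,7-dihydroisoquinoline-6,8-dione 6-(ethylene ketal) (2.2 equiv); 20 butane-1,4-diyl bis(trifluoromethanesulfonate)
Product: 21 2,2'-(butane-1,4-diyl)bis{(7S)-7-acetoxy-3-[(1E,3E,5S)-3,5-dimethylhepta-1,3-dien-1-yl]-6,6-(ethylenedioxy)-7-methyl-8-oxo-5,6,7,8-tetrahydroisoquinolin-2-ium} bis(trifluoromethanesulfonate)
Conditions: MeCN, 4 Å molecular sieves, 25 → 40 °C; precipitation with Et2O
Reagents that add atoms: none
Why: Menshutkin-type N-alkylation: the pyridine nitrogen is the only nucleophile left in 18, and the primary triflate is reactive enough at both chain ends to overcome the ortho dienyl group and the electron-poor ring, giving the bis(pyridinium) salt.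

Step 14
Reactants: 21 2,2'-(butane-1,4-diyl)bis{(7S)-7-acetoxy-3-[(1E,3E,5S)-3,5-dimethylhepta-1,3-dien-1-yl]-6,6-(ethylenedioxy)-7-methyl-8-oxo-5,6,7,8-tetrahydroisoquinolin-2-ium} bis(trifluoromethanesulfonate)
Product: 22 2,2'-(butane-1,4-diyl)bis{(7R)-7-acetoxy-3-[(1E,3E,5S)-3,5-dimethylhepta-1,3-dien-1-yl]-7-methylisoquinoline-6,8(2H,7H)-dione}
Conditions: NaOAc (6 equiv), AcOH–H2O–MeCN (1:1:2), 45 °C; then aq. NaHCO3
Reagents that add atoms: water, O
Why: Ketal hydrolysis by elimination–addition: acetate removes the C5–H acidified by the N-alkylpyridinium, the dienamine so formed expels a ketal oxygen from C6, water adds, ethylene glycol leaves, and the final proton loss gives the neutral, strongly stabilised vinylogous pyridone in both halves while the buffer spares the tertiary acetates.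

Step 15
Reactants: 22 2,2'-(butane-1,4-diyl)bis{(7R)-7-acetoxy-3-[(1E,3E,5S)-3,5-dimethylhepta-1,3-dien-1-yl]-7-methylisoquinoline-6,8(2H,7H)-dione}
Product: 23 Penazaphilone I, 2,2'-(butane-1,4-diyl)bis{(7S)-7-acetoxy-5-chloro-3-[(1E,3E,5S)-3,5-dimethylhepta-1,3-dien-1-yl]-7-methylisoquinoline-6,8(2H,7H)-dione}
Conditions: N-chlorosuccinimide (2.1 equiv), MeCN, 0 → 25 °C, dark
Reagents that add atoms: N-chlorosuccinimide, O=C1CCC(=O)N1Cl
Why: Electrophilic α-chlorination of the vinylogous amide: attack of the chloronium equivalent at C5 gives an aromatic pyridinium intermediate (attack at C4 or on the chain would not), and loss of the C5 proton restores the chromophore in each half, the stereocentres being untouched.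

Compound list
1 | (S)-2-methylbutan-1-ol | CC[C@H](C)CO | starting material
2 | 2-(triphenylphosphoranylidene)propanal | CC(C=O)=P(c1ccccc1)(c1ccccc1)c1ccccc1 | starting material
3 | (S)-2-methylbutanal | CC[C@H](C)C=O | intermediate
4 | (2E,4S)-2,4-dimethylhex-2-enal | CC[C@H](C)/C=C(C)/C=O | intermediate
5 | 2-(dichloromethyl)-4,4,5,5-tetramethyl-1,3,2-dioxaborolane | ClC(Cl)B1OC(C)(C)C(C)(C)O1 | starting material
6 | 2-[(1E,3E,5S)-3,5-dimethylhepta-1,3-dien-1-yl]-4,4,5,5-tetramethyl-1,3,2-dioxaborolane | CC[C@H](C)/C=C(C)/C=C/B1OC(C)(C)C(C)(C)O1 | intermediate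
7 | 6-chloro-4-methylpyridine-3-carbaldehyde | Cc1cc(Cl)ncc1C=O | starting material
8 | 2-chloro-5-(1,3-dioxolan-2-yl)-4-methylpyridine | Cc1cc(Cl)ncc1C1OCCO1 | intermediate
9 | 2-chloro-4-(chloromethyl)-5-(1,3-dioxolan-2-yl)pyridine | ClCc1cc(Cl)ncc1C1OCCO1 | intermediate
10 | ethyl 1,3-dithiane-2-carboxylate | CCOC(=O)C1SCCCS1 | starting material
11 | ethyl 2-{[2-chloro-5-(1,3-dioxolan-2-yl)pyridin-4-yl]methyl}-1,3-dithiane-2-carboxylate | CCOC(=O)C1(Cc2cc(Cl)ncc2C2OCCO2)SCCCS1 | intermediate
12 | ethyl 2-{[2-chloro-5-(1,3-dioxolan-2-yl)pyridin-4-yl]methyl}-1,3-dioxolane-2-carboxylate | CCOC(=O)C1(Cc2cc(Cl)ncc2C2OCCO2)OCCO1 | intermediate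
13 | 2-{[2-chloro-5-(1,3-dioxolan-2-yl)pyridin-4-yl]methyl}-N-methoxy-N-methyl-1,3-dioxolane-2-carboxamide (Weinreb amide) | CON(C)C(=O)C1(Cc2cc(Cl)ncc2C2OCCO2)OCCO1 | intermediate
14 | 1-(2-{[2-chloro-5-(1,3-dioxolan-2-yl)pyridin-4-yl]methyl}-1,3-dioxolan-2-yl)ethan-1-one | CC(=O)C1(Cc2cc(Cl)ncc2C2OCCO2)OCCO1 | intermediate
15 | 4-[(2-acetyl-1,3-dioxolan-2-yl)methyl]-6-chloropyridine-3-carbaldehyde | CC(=O)C1(Cc2cc(Cl)ncc2C=O)OCCO1 | intermediate
16 | 4-[(2-acetyl-1,3-dioxolan-2-yl)methyl]-6-[(1E,3E,5S)-3,5-dimethylhepta-1,3-dien-1-yl]pyridine-3-carbaldehyde | O=Cc1cnc(/C=C/C(C)=C/[C@@H](C)CC)cc1CC1(OCCO1)C(C)=O | intermediate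
17 | (7S)-3-[(1E,3E,5S)-3,5-dimethylhepta-1,3-dien-1-yl]-7-hydroxy-7-methyl-5,7-dihydroisoquinoline-6,8-dione 6-(ethylene ketal) | O=C1c2cnc(/C=C/C(C)=C/[C@@H](C)CC)cc2CC2(OCCO2)[C@@]1(C)O | intermediate
18 | (7S)-7-acetoxy-3-[(1E,3E,5S)-3,5-dimethylhepta-1,3-dien-1-yl]-7-methyl-5,7-dihydroisoquinoline-6,8-dione 6-(ethylene ketal) | O=C1c2cnc(/C=C/C(C)=C/[C@@H](C)CC)cc2CC2(OCCO2)[C@@]1(C)OC(C)=O | intermediate
19 | butane-1,4-diol | OCCCCO | starting material
20 | butane-1,4-diyl bis(trifluoromethanesulfonate) | O=S(=O)(OCCCCOS(=O)(=O)C(F)(F)F)C(F)(F)F | intermediate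
21 | 2,2'-(butane-1,4-diyl)bis{(7S)-7-acetoxy-3-[(1E,3E,5S)-3,5-dimethylhepta-1,3-dien-1-yl]-6,6-(ethylenedioxy)-7-methyl-8-oxo-5,6,7,8-tetrahydroisoquinolin-2-ium} bis(trifluoromethanesulfonate) | CC[C@H](C)/C=C(C)/C=C/c1cc2c(c[n+]1CCCC[n+]1cc3c(cc1/C=C/C(C)=C/[C@@H](C)CC)CC1(OCCO1)[C@@](C)(OC(C)=O)C3=O)C(=O)[C@](C)(OC(C)=O)C1(OCCO1)C2.[O-]S(=O)(=O)C(F)(F)F.[O-]S(=O)(=O)C(F)(F)F | intermediate
22 | 2,2'-(butane-1,4-diyl)bis{(7R)-7-acetoxy-3-[(1E,3E,5S)-3,5-dimethylhepta-1,3-dien-1-yl]-7-methylisoquinoline-6,8(2H,7H)-dione} | CC[C@H](C)/C=C(C)/C=C/C1=CC2=CC(=O)[C@@](C)(OC(C)=O)C(=O)C2=CN1CCCCN1C=C2C(=O)[C@](C)(OC(C)=O)C(=O)C=C2C=C1/C=C/C(C)=C/[C@@H](C)CC | intermediate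
23 | Penazaphilone I | CC[C@H](C)/C=C(C)/C=C/C1=CC2=C(Cl)C(=O)[C@@](C)(OC(C)=O)C(=O)C2=CN1CCCCN1C=C2C(=O)[C@](C)(OC(C)=O)C(=O)C(Cl)=C2C=C1/C=C/C(C)=C/[C@@H](C)CC | target

Total step count: 15. Longest linear sequence: 12 steps (steps 3 to 11 and 13 to 15, from 7).

Steps most likely to fail

1. Step 10. What may go wrong: sluggish addition of the acyl anion equivalent to the hindered α,α-dialkoxy ketone, base-induced aldol closure of the methyl ketone onto the aldehyde, or erosion of the C7 configuration by retro-benzoin equilibration. The fallback sets out from 15 and comes back at 17. Reductive ketyl–carbonyl (pinacol-type) cyclisation of 15 with SmI2 and t-BuOH in THF at −78 °C, in which the easily reduced pyridine aldehyde forms the ketyl and closes ring B, should give the racemic cis-diol F1. Oxidation of its secondary pyridylic alcohol with 2-iodoxybenzoic acid in DMSO gives the racemic chloro ketol F2. Preparative chromatography on a chiral stationary phase supplies the (7S)-chloro ketol F3, and Suzuki–Miyaura coupling of F3 with 6 under the conditions of step 9 gives 17.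

2. Step 14. What may go wrong: incomplete unmasking at one of the two ketals, cleavage of the tertiary acetates, or degradation of the doubly charged salt on prolonged warming. The fallback sets out from 18 and comes back at 22, bypassing step 13 as well. The ketal is removed on the neutral monomer 18 in AcOH–H2O with NaOAc at 60 °C, where the N-protonated pyridine plays the part of the N-alkylpyridinium, to give the N–H vinylogous pyridone F4. Two molecules of F4 are then joined by N-alkylation with 1,4-diiodobutane and Cs2CO3 in DMF at 40 °C; the soft iodide should favour nitrogen over the C6 oxygen, as with 4-pyridones, and this gives 22.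

3. Step 6. What may go wrong: over-oxidation at sulfur without C–S cleavage, loss of the C5 proton from the cationic intermediates (vinyl sulfide or enol ether formation), or acetal scrambling with the neighbouring aryl dioxolane. The fallback sets out from 8 and comes back at 13; it replaces steps 4 to 6 by acylation and thermodynamic ketalisation. The picolyl anion from 8 (LiN(iPr)2, THF, −78 °C) is added to excess dimethyl oxalate at −78 °C and quenched cold with AcOH to give the pyridylpyruvate F5. Ketalisation with a large excess of ethylene glycol (TsOH, benzene, Dean–Stark) gives the methyl dioxolane ester F6, and aminolysis of F6 under the conditions of step 7 gives the Weinreb amide 13 and from it 14.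

Further compounds
F1 | step 10 | rac-cis-3-chloro-7,8-dihydroxy-7-methyl-7,8-dihydroisoquinolin-6(5H)-one ethylene ketal (racemate, drawn as the 7S,8S enantiomer) | O[C@H]1c2cnc(Cl)cc2CC2(OCCO2)[C@@]1(C)O
F2 | step 10 | rac-3-chloro-7-hydroxy-7-methyl-5,7-dihydroisoquinoline-6,8-dione 6-(ethylene ketal) (racemate) | O=C1c2cnc(Cl)cc2CC2(OCCO2)C1(C)O
F3 | step 10 | (7S)-3-chloro-7-hydroxy-7-methyl-5,7-dihydroisoquinoline-6,8-dione 6-(ethylene ketal) | O=C1c2cnc(Cl)cc2CC2(OCCO2)[C@@]1(C)O
F4 | step 14 | (7R)-7-acetoxy-3-[(1E,3E,5S)-3,5-dimethylhepta-1,3-dien-1-yl]-7-methylisoquinoline-6,8(2H,7H)-dione | CC[C@H](C)/C=C(C)/C=C/C1=CC2=CC(=O)[C@@](C)(OC(C)=O)C(=O)C2=CN1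
F5 | step 6 | methyl 3-[2-chloro-5-(1,3-dioxolan-2-yl)pyridin-4-yl]-2-oxopropanoate | COC(=O)C(=O)Cc1cc(Cl)ncc1C1OCCO1
F6 | step 6 | methyl 2-{[2-chloro-5-(1,3-dioxolan-2-yl)pyridin-4-yl]methyl}-1,3-dioxolane-2-carboxylate | COC(=O)C1(Cc2cc(Cl)ncc2C2OCCO2)OCCO1
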